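**Plan**
- Retrosynthesis: after late functional-group changes, ring A is cut at C1=C2 (aldol condensation), rings B and C are cut together at C5–C6 and C8–C9 (tandem Michael–Michael), then C4=C5 (Knoevenagel), C6=C8 (olefination) and C12–C13 (union of two fragments).
- Forward: ring D comes from a purchased cyclopentenone and is joined to an acyclic C10 fragment; rings C and B then close in one operation, ring A is closed next, and C11, C16, C3, C7 and C19 are adjusted last.
- Enabling feature: in ring B, C9 and C5 flank the quaternary C10. C6 carries the carboxyl-level carbon C7, so C8=C6 is a Michael acceptor. A temporary C11 ketone in ring C makes C9 a donor, and a temporary alkylidene acetoacetate at C5 is the second acceptor and already holds C2, C3, C4 and C19 of ring A.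
- Stereochemistry: C10 from desymmetrisation of a prochiral diol; C13 from anti addition to (R)-4-silyloxycyclopentenone; C8 from the tether; C5 from allylic 1,3-strain; C9 and C6 by equilibration.
- Later centres: C4 by methylation anti to C20, C3 by bulky hydride, C16 by exo Grignard addition.

Key step: step 13

Remark: locants C1–C20 are those of the gibberellane skeleton. Compounds 12, 13, 14 and 16 are carried as E/Z mixtures at C6=C8 and C4=C5, which is without consequence because both double bonds are consumed in step 13. C4 in 18–20 is an epimerizable β-keto ester centre and is left undefined.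

**Step 1**
Reactants: 1 diethyl 2-methylmalonate
Product: 2 diethyl 2-allyl-2-methylmalonate
Conditions: NaH, allyl bromide, THF, 0 °C to rt
Reagents that add atoms: allyl bromide, C=CCBr
Why: Malonic ester alkylation of the sodium enolate builds the prochiral quaternary carbon that becomes C10, with C9, C11 and C12 in the allyl group.

**Step 2**
Reactants: 2 diethyl 2-allyl-2-methylmalonate
Product: 3 2-allyl-2-methylpropane-1,3-diol
Conditions: LiAlH4, THF, 0 °C to reflux
Reagents that add atoms: none
Why: LiAlH4 reduction of both esters gives the prochiral 2,2-disubstituted propane-1,3-diol.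

**Step 3**
Reactants: 3 2-allyl-2-methylpropane-1,3-diol
Product: 4 (R)-2-(hydroxymethyl)-2-methylpent-4-en-1-yl benzoate
Conditions: CuCl2 (5 mol%), 2,2'-isopropylidenebis(4-phenyl-2-oxazoline) (5 mol%; the ligand antipode that delivers the R monoester is used), BzCl, Et3N, THF, −78 to −40 °C
Reagents that add atoms: benzoyl chloride, O=C(Cl)c1ccccc1
Why: Copper–bis(oxazoline)-catalysed desymmetrising monobenzoylation of a prochiral 2,2-disubstituted 1,3-diol acylates one enantiotopic CH2OH arm of the chiral copper diolate and so sets the quaternary stereocentre C10.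

**Step 4**
Reactants: 4 (R)-2-(hydroxymethyl)-2-methylpent-4-en-1-yl benzoate
Product: 5 (S)-2-formyl-2-methylpent-4-en-1-yl benzoate
Conditions: Dess–Martin periodinane, NaHCO3, CH2Cl2, 0 °C to rt
Reagents that add atoms: none
Why: Dess–Martin oxidation of the free neopentyl alcohol gives the non-enolizable aldehyde (future C1) and leaves the benzoate arm (future C5) untouched.

**Step 5**
Reactants: 5 (S)-2-formyl-2-methylpent-4-en-1-yl benzoate
Product: 6 (S)-2-(dimethoxymethyl)-2-methylpent-4-en-1-yl benzoate
Conditions: HC(OMe)3, MeOH, PPTS (cat.), rt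
Reagents that add atoms: trimethyl orthoformate, COC(OC)OC
Why: Acid-catalysed acetalisation masks C1 as a branched, base-stable dimethyl acetal that later steers the facial course at C5.

**Step 6**
Reactants: 6 (S)-2-(dimethoxymethyl)-2-methylpent-4-en-1-yl benzoate
Product: 7 (S)-2-(dimethoxymethyl)-2-methyl-4-oxopentyl benzoate
Conditions: PdCl2 (10 mol%), Cu(OAc)2 (20 mol%), O2 (1 atm), DMA/H2O, rt
Reagents that add atoms: water, O
Why: Tsuji–Wacker oxidation of the terminal alkene gives the methyl ketone with Markovnikov selectivity, creating the C11 carbonyl with C12 as its methyl group; copper acetate keeps the medium non-acidic for the acetal.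

**Step 7**
Reactants: 7 (S)-2-(dimethoxymethyl)-2-methyl-4-oxopentyl benzoate
Product: 8 (S)-2-(dimethoxymethyl)-2-methyl-4-(trimethylsilyloxy)pent-4-en-1-yl benzoate
Conditions: LiN(SiMe3)2, Me3SiCl, THF, −78 °C
Reagents that add atoms: chlorotrimethylsilane, C[Si](C)(C)Cl
Why: Kinetic deprotonation at the unhindered methyl group (the other α-CH2 is neopentyl) followed by O-silylation gives the terminal silyl enol ether.

**Step 8**
Reactants: 8 (S)-2-(dimethoxymethyl)-2-methyl-4-(trimethylsilyloxy)pent-4-en-1-yl benzoate; 9 (R)-4-(tert-butyldimethylsilyloxy)cyclopent-2-en-1-one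
Product: 11 (S)-5-[(1R,2R)-2-(tert-butyldimethylsilyloxy)-4-oxocyclopentyl]-2-(dimethoxymethyl)-2-methyl-4-oxopentyl benzoate, via cyclopentenyl trimethylsilyl ether 10 (not isolated)
Conditions: tris(dimethylamino)sulfonium difluorotrimethylsilicate (5 mol%), THF, −78 to −30 °C; then AcOH, H2O/THF, 0 °C
Reagents that add atoms: none
Why: Fluoride-catalysed Mukaiyama–Michael addition forms C12–C13; the nucleophile enters anti to the C16 silyloxy group, as in prostaglandin-type conjugate additions, which sets C13, and the ring enol silane 10 is hydrolysed on work-up.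

**Step 9**
Reactants: 11 (S)-5-[(1R,2R)-2-(tert-butyldimethylsilyloxy)-4-oxocyclopentyl]-2-(dimethoxymethyl)-2-methyl-4-oxopentyl benzoate
Product: 12 methyl (cyclopentylidene)acetate from 11 (C8=C6 enoate; E/Z mixture; stereocentres as in 11)
Conditions: (MeO)2P(O)CH2CO2Me, NaH, THF, 0 °C to rt
Reagents that add atoms: trimethyl phosphonoacetate, COC(=O)CP(=O)(OC)OC
Why: Horner–Wadsworth–Emmons olefination should occur at the unhindered cyclopentanone C8 in preference to the C11 ketone flanked by the neopentyl C9, giving the C8=C6–C7 enoate whose geometry is irrelevant later.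

**Step 10**
Reactants: 12 methyl (cyclopentylidene)acetate from 11
Product: 13 primary C5 alcohol from 12 (benzoate removed; stereocentres unchanged)
Conditions: K2CO3 (cat.), MeOH, 0 °C
Reagents that add atoms: none
Why: Base-catalysed transesterification removes the benzoate while the methyl enoate, acetal and silyl ether are unaffected.

**Step 11**
Reactants: 13 primary C5 alcohol from 12
Product: 14 C5 aldehyde from 13 (stereocentres unchanged)
Conditions: Dess–Martin periodinane, NaHCO3, CH2Cl2, 0 °C to rt
Reagents that add atoms: none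
Why: Dess–Martin oxidation gives the non-enolizable neopentyl aldehyde at C5.

**Step 12**
Reactants: 14 C5 aldehyde from 13; 15 tert-butyl acetoacetate
Product: 16 alkylidene acetoacetate from 14 (C5=C4 acceptor; E/Z mixture)
Conditions: piperidine (20 mol%), AcOH (20 mol%), benzene, 4 Å molecular sieves, 40 °C
Reagents that add atoms: none
Why: Knoevenagel condensation installs the doubly activated C5=C4 acceptor, which already carries C2, C3, C4 and C19 of ring A.

**Step 13**
Reactants: 16 alkylidene acetoacetate from 14
Product: 18 ring A-seco precursor (rings B C D closed; 11-ketone; tert-butyl 3-oxobutanoate unit at C5; methyl ester C7; dimethyl acetal C1; 16-OTBS), via ring C-closed mono-Michael adduct 17 (not isolated)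
Conditions: KOt-Bu (1.2 equiv), THF, −40 to 0 °C; then t-BuOH, rt; AcOH quench
Reagents that add atoms: none
Why: KOt-Bu reversibly enolizes the C11 ketone, and only the C9 enolate has an allowed closure (6-(enolendo)-exo-trig onto C8, the β-carbon of the C8=C6 enoate), whereas the C12 enolate could reach C5 only by a disfavoured 5-(enolendo)-exo-trig path; ring C therefore closes first, and the C6 ester enolate so formed adds 5-(enolexo)-exo-trig to C5 of the alkylidene acetoacetate, closing ring B and ending as the stable β-keto ester enolate. The closest known reaction type is the intramolecular tandem Michael–Michael (double Michael) annulation of a ketone enolate with two tethered acceptors, here a formal [3+2] union of the C9–C10–C5 unit with C8=C6. C8 is fixed by the C13–C12–C11 tether, which can deliver C9 only to the ring D face cis to C12 (bicyclo[3.2.1]octane formation). C5 is set by allylic 1,3-strain in the trisubstituted alkylidene acetoacetate: the C20 methyl eclipses C5=C4, the bulky CH(OMe)2 group (C1) lies on the face away from C9, and C6 enters from the C9 face, so C4 ends cis to C20 and trans to C1 as the later trans A/B fusion requires. C9 (α to the C11 ketone) and C6 (α to the ester) should equilibrate under the conditions to the cis-fused B/C hydrindanone (H9 cis to C15, the preferred form of angularly substituted hydrindan-4-ones) and to the ester trans to the C5 substituent. The step needs enolate regioselectivity and discrimination between two acceptors; Baldwin's rules for enolates secure the first, and the second follows because the more electrophilic C5=C4 acceptor is within allowed reach only of the C6 enolate.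

**Step 14**
Reactants: 18 ring A-seco precursor
Product: 20 ring A enone β-keto ester (C1=C2; 3-ketone; 4-CO2t-Bu; 11-ketone; 7-methyl ester; 16-OTBS; A/B trans), via C1 keto aldehyde 19 (not isolated)
Conditions: PPTS, acetone/H2O (10:1), 45 °C; then pyrrolidine (0.3 equiv), AcOH (0.3 equiv), toluene, 60 °C
Reagents that add atoms: none
Why: Mild acetal hydrolysis unveils the non-enolizable C1 aldehyde, which is 1,5-related to the C3 ketone, and a Robinson-type (Hagemann-type) intramolecular aldol condensation of the C2 methyl (6-(enolendo)-exo-trig) closes ring A; because C1 and C4 sit on opposite faces of ring B after step 13, the A/B fusion is trans.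

**Step 15**
Reactants: 20 ring A enone β-keto ester
Product: 21 C4-methylated enone (C18 methyl trans to C20; C19 tert-butyl ester cis to C20)
Conditions: MeI, K2CO3, acetone, rt
Reagents that add atoms: iodomethane, CI
Why: C-alkylation of the β-keto ester enolate; MeI should approach C4 anti to the axial C20 methyl, so C18 ends trans and the C19 ester cis to C20.

**Step 16**
Reactants: 21 C4-methylated enone
Product: 22 C11 enol triflate (C11=C12)
Conditions: KN(SiMe3)2 (1.1 equiv), THF, −78 °C; then PhNTf2
Reagents that add atoms: N-phenylbis(trifluoromethanesulfonimide), O=S(=O)(N(c1ccccc1)S(=O)(=O)C(F)(F)F)C(F)(F)F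
Why: The ring A enone has no enolizable hydrogen, so kinetic deprotonation takes place at the accessible C12 methylene of the C11 ketone and the enolate is trapped as the enol triflate.

**Step 17**
Reactants: 22 C11 enol triflate
Product: 23 11,12-alkene (ring A enone retained)
Conditions: Pd(OAc)2 (5 mol%), PPh3 (10 mol%), HCO2H, Bu3N, DMF, 60 °C
Reagents that add atoms: none
Why: Palladium-catalysed formate reduction of the enol triflate replaces C–OTf by C–H and removes the C11 oxygen that served as the activating group.

**Step 18**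
Reactants: 23 11,12-alkene
Product: 24 saturated 3-ketone (19-tert-butyl ester; 7-methyl ester; 16-OTBS)
Conditions: H2 (1 atm), 10% Pd/C, EtOAc, rt
Reagents that add atoms: none
Why: Heterogeneous hydrogenation saturates C11=C12 and C1=C2; no stereocentre is formed.

**Step 19**
Reactants: 24 saturated 3-ketone
Product: 25 16-alcohol (hydroxyl exo)
Conditions: HF·pyridine, THF/pyridine, 0 °C to rt
Reagents that add atoms: none
Why: Fluoride cleavage of the secondary silyl ether under mildly acidic conditions spares the tert-butyl ester and the non-enolizable β-keto ester.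

**Step 20**
Reactants: 25 16-alcohol
Product: 26 3,16-diketone
Conditions: Dess–Martin periodinane, NaHCO3, CH2Cl2, rt
Reagents that add atoms: none
Why: Dess–Martin oxidation gives the bicyclo[3.2.1]octan-16-one.

**Step 21**
Reactants: 26 3,16-diketone
Product: 27 16-methyl-16-carbinol (methyl exo; hydroxyl endo; 3-ketone retained)
Conditions: MeMgBr (1.3 equiv), THF, −78 to −40 °C
Reagents that add atoms: methylmagnesium bromide, C[Mg]Br
Why: Grignard addition to the unhindered C16 ketone from the exo face (anti to the C11–C12 bridge) gives the exo methyl and endo hydroxyl; the C3 ketone next to the quaternary C4 and the two hindered esters are expected to react much more slowly.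

**Step 22**
Reactants: 27 16-methyl-16-carbinol
Product: 28 3-alcohol (axial hydroxyl trans to the C19 ester)
Conditions: LiBH(s-Bu)3, THF, −78 °C
Reagents that add atoms: none
Why: The bulky hydride should attack the C3 ketone along the equatorial trajectory, as is usual for 4,4-disubstituted 3-ketones, giving the axial alcohol trans to C19.

**Step 23**
Reactants: 28 3-alcohol
Product: 29 triol tert-butyl ester (C7 CH2OH)
Conditions: LiBH4, THF/MeOH, 0 to 40 °C
Reagents that add atoms: none
Why: LiBH4 reduces the C7 methyl ester to the primary alcohol while the tert-butyl ester on the quaternary C4 is inert.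

**Step 24**
Reactants: 29 triol tert-butyl ester
Product: 31 CNP0170663.1, via tris(trimethylsilyl) ether trimethylsilyl ester 30 (not isolated)
Conditions: Me3SiOTf, 2,6-lutidine, CH2Cl2, 0 °C to rt; then MeOH, citric acid, rt
Reagents that add atoms: none
Why: Silyl triflate-mediated cleavage of the tert-butyl ester proceeds by alkyl–oxygen fission (loss of isobutene), which is insensitive to crowding at C19, and the transient silylation protects the tertiary C16 alcohol from ionisation before mild methanolysis frees the acid and the hydroxyls.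

**Compound list**
1 | diethyl 2-methylmalonate | CCOC(=O)C(C)C(=O)OCC | starting material
2 | diethyl 2-allyl-2-methylmalonate | CCOC(=O)C(C)(CC=C)C(=O)OCC | intermediate
3 | 2-allyl-2-methylpropane-1,3-diol | C=CCC(C)(CO)CO | intermediate
4 | (R)-2-(hydroxymethyl)-2-methylpent-4-en-1-yl benzoate | C=CC[C@](C)(CO)COC(=O)c1ccccc1 | intermediate
5 | (S)-2-formyl-2-methylpent-4-en-1-yl benzoate | C=CC[C@](C)(C=O)COC(=O)c1ccccc1 | intermediate
6 | (S)-2-(dimethoxymethyl)-2-methylpent-4-en-1-yl benzoate | C=CC[C@](C)(C(OC)OC)COC(=O)c1ccccc1 | intermediate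
7 | (S)-2-(dimethoxymethyl)-2-methyl-4-oxopentyl benzoate | CC(=O)C[C@](C)(C(OC)OC)COC(=O)c1ccccc1 | intermediate
8 | (S)-2-(dimethoxymethyl)-2-methyl-4-(trimethylsilyloxy)pent-4-en-1-yl benzoate | C=C(O[Si](C)(C)C)C[C@](C)(C(OC)OC)COC(=O)c1ccccc1 | intermediate
9 | (R)-4-(tert-butyldimethylsilyloxy)cyclopent-2-en-1-one | O=C1C=C[C@H](O[Si](C)(C)C(C)(C)C)C1 | starting material
10 | cyclopentenyl trimethylsilyl ether of 11 (C8 enol silane, C8=C14) | C[Si](C)(C)OC1=C[C@@H](CC(=O)C[C@](C)(C(OC)OC)COC(=O)c2ccccc2)[C@H](O[Si](C)(C)C(C)(C)C)C1 | intermediate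
11 | (S)-5-[(1R,2R)-2-(tert-butyldimethylsilyloxy)-4-oxocyclopentyl]-2-(dimethoxymethyl)-2-methyl-4-oxopentyl benzoate | O=C1C[C@@H](CC(=O)C[C@](C)(C(OC)OC)COC(=O)c2ccccc2)[C@H](O[Si](C)(C)C(C)(C)C)C1 | intermediate
12 | methyl (cyclopentylidene)acetate from 11 (C8=C6 enoate, E/Z mixture, stereocentres as in 11) | COC(=O)C=C1C[C@@H](CC(=O)C[C@](C)(C(OC)OC)COC(=O)c2ccccc2)[C@H](O[Si](C)(C)C(C)(C)C)C1 | intermediate
13 | primary C5 alcohol from 12 (benzoate removed) | COC(=O)C=C1C[C@@H](CC(=O)C[C@](C)(C(OC)OC)CO)[C@H](O[Si](C)(C)C(C)(C)C)C1 | intermediate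
14 | C5 aldehyde from 13 | COC(=O)C=C1C[C@@H](CC(=O)C[C@](C)(C(OC)OC)C=O)[C@H](O[Si](C)(C)C(C)(C)C)C1 | intermediate
15 | tert-butyl acetoacetate | CC(=O)CC(=O)OC(C)(C)C | starting material
16 | alkylidene acetoacetate from 14 (tert-butyl 2-acetylalk-2-enoate, C5=C4, E/Z mixture) | COC(=O)C=C1C[C@@H](CC(=O)C[C@](C)(C(OC)OC)C=C(C(C)=O)C(=O)OC(C)(C)C)[C@H](O[Si](C)(C)C(C)(C)C)C1 | intermediate
17 | ring C-closed mono-Michael adduct (bicyclo[3.2.1]octan-11-one, C8 bears CH2CO2Me, C5=C4 acceptor intact) | CC(=O)C(C(=O)OC(C)(C)C)=C[C@@](C)(C(OC)OC)[C@@H]1C(=O)C[C@@H]2C[C@@]1(CC(=O)OC)C[C@H]2O[Si](C)(C)C(C)(C)C | intermediate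
18 | ring A-seco precursor: rings B, C, D closed; C10 bears methyl and CH(OMe)2 (C1); C5 bears CH(COCH3)CO2t-Bu; C6 bears CO2Me; 11-ketone; 16-OTBS exo; H5, H9 and C7 on the face opposite the C20 methyl | C[C@@]1(C(OC)OC)[C@@H](C(C(C)=O)C(=O)OC(C)(C)C)[C@H](C(=O)OC)[C@@]23C[C@@H](CC(=O)[C@@H]12)[C@H](O[Si](C)(C)C(C)(C)C)C3 | intermediate
19 | C1 keto aldehyde from 18 (acetal hydrolysed) | C[C@@]1(C=O)[C@@H](C(C(C)=O)C(=O)OC(C)(C)C)[C@H](C(=O)OC)[C@@]23C[C@@H](CC(=O)[C@@H]12)[C@H](O[Si](C)(C)C(C)(C)C)C3 | intermediate
20 | gibberellane tetracycle, ring A enone β-keto ester: C1=C2, 3-oxo, 4-CO2t-Bu (no C18), 11-oxo, 7-methyl ester, 16-OTBS; A/B trans, natural configuration at C5, C6, C8, C9, C10, C13 | C[C@@]12C=CC(=O)C(C(=O)OC(C)(C)C)[C@H]1[C@H](C(=O)OC)[C@@]13C[C@@H](CC(=O)[C@@H]21)[C@H](O[Si](C)(C)C(C)(C)C)C3 | intermediate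
21 | C4-methylated enone: as 20 with C18 methyl trans and C19 tert-butyl ester cis to C20 | C[C@@]12C=CC(=O)[C@@](C)(C(=O)OC(C)(C)C)[C@H]1[C@H](C(=O)OC)[C@@]13C[C@@H](CC(=O)[C@@H]21)[C@H](O[Si](C)(C)C(C)(C)C)C3 | intermediate
22 | C11 enol triflate of 21 (C11=C12) | C[C@@]12C=CC(=O)[C@@](C)(C(=O)OC(C)(C)C)[C@H]1[C@H](C(=O)OC)[C@@]13C[C@@H](C=C(OS(=O)(=O)C(F)(F)F)[C@@H]21)[C@H](O[Si](C)(C)C(C)(C)C)C3 | intermediate
23 | 1,11-diene: ring A enone with C11=C12 alkene | C[C@@]12C=CC(=O)[C@@](C)(C(=O)OC(C)(C)C)[C@H]1[C@H](C(=O)OC)[C@@]13C[C@@H](C=C[C@@H]21)[C@H](O[Si](C)(C)C(C)(C)C)C3 | intermediate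
24 | saturated 3-ketone: 19-tert-butyl ester, 7-methyl ester, 16-OTBS (exo) | C[C@@]12CCC(=O)[C@@](C)(C(=O)OC(C)(C)C)[C@H]1[C@H](C(=O)OC)[C@@]13C[C@@H](CC[C@@H]21)[C@H](O[Si](C)(C)C(C)(C)C)C3 | intermediate
25 | 16-alcohol (exo hydroxyl) of 24 | C[C@@]12CCC(=O)[C@@](C)(C(=O)OC(C)(C)C)[C@H]1[C@H](C(=O)OC)[C@@]13C[C@@H](CC[C@@H]21)[C@H](O)C3 | intermediate
26 | 3,16-diketone | C[C@@]12CCC(=O)[C@@](C)(C(=O)OC(C)(C)C)[C@H]1[C@H](C(=O)OC)[C@@]13C[C@@H](CC[C@@H]21)C(=O)C3 | intermediate
27 | 16-methyl-16-carbinol (methyl exo, hydroxyl endo), 3-ketone | C[C@@]12CCC(=O)[C@@](C)(C(=O)OC(C)(C)C)[C@H]1[C@H](C(=O)OC)[C@@]13C[C@@H](CC[C@@H]21)[C@@](C)(O)C3 | intermediate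
28 | 3-alcohol (axial, trans to C19), 19-tert-butyl ester, 7-methyl ester | C[C@@]12CC[C@H](O)[C@@](C)(C(=O)OC(C)(C)C)[C@H]1[C@H](C(=O)OC)[C@@]13C[C@@H](CC[C@@H]21)[C@@](C)(O)C3 | intermediate
29 | triol tert-butyl ester (C7 CH2OH) | C[C@@]12CC[C@H](O)[C@@](C)(C(=O)OC(C)(C)C)[C@H]1[C@H](CO)[C@@]13C[C@@H](CC[C@@H]21)[C@@](C)(O)C3 | intermediate
30 | tris(trimethylsilyl) ether trimethylsilyl ester of the target | C[C@@]12CC[C@H](O[Si](C)(C)C)[C@@](C)(C(=O)O[Si](C)(C)C)[C@H]1[C@H](CO[Si](C)(C)C)[C@@]13C[C@@H](CC[C@@H]21)[C@@](C)(O[Si](C)(C)C)C3 | intermediate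
31 | CNP0170663.1 (3,7,16-trihydroxy-16-methyl gibberellan-19-oic acid, configuration as given) | C[C@@]12CC[C@H](O)[C@@](C)(C(=O)O)[C@H]1[C@H](CO)[C@@]13C[C@@H](CC[C@@H]21)[C@@](C)(O)C3 | target

**Totals**
Total step count: 24. Longest linear sequence: 24 steps (1 to 31); 9 and 15 enter as purchased fragments.

**Steps most likely to fail**

Step 13. The cascade may be diverted by attack of the C12-side enolate or of alkoxide on the very electrophilic C5=C4 acceptor, by elimination of the C16 silyloxy group from the dienolate of the enoate before ring C closes, or by incomplete equilibration at C9. The fallback runs the two Michael additions separately. It sets out from 13: KOt-Bu in THF closes ring C alone and should give the ring C-closed hydroxy keto ester F1. Dess–Martin oxidation gives the corresponding C5 aldehyde F2. Knoevenagel condensation with 15 gives 17, now isolated, and a second base treatment closes ring B, coming back to the route at 18.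

Step 9. Under the basic olefination the β-silyloxy cyclopentanone may lose the silyloxy group by β-elimination, or the C11 ketone may react. The fallback sets out from 11: a Reformatsky addition (Zn, methyl bromoacetate, THF) under non-basic conditions should give the tertiary β-hydroxy ester F3, and dehydration with the Burgess reagent comes back to the route at 12.

Step 21. The Grignard reagent may add to or enolize the C3 ketone, or attack the C7 ester. The fallback takes the C3 carbonyl out of play before ring D is unmasked. It sets out from 24: LiBH(s-Bu)3 gives the 3-ol silyl ether F4, and HF·pyridine gives the 3,16-diol F5. A nitroxyl oxidation (TEMPO, PhI(OAc)2), which should discriminate the unhindered C16 hydroxyl from the axial neopentyl C3 hydroxyl, gives the 3-hydroxy-16-ketone F6. MeMgBr (2.5 equiv) then comes back to the route at 28.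

**Further compounds**
F1 | step 13 | ring C-closed hydroxy keto ester (from 13; C5 as CH2OH) | OC[C@@](C)(C(OC)OC)[C@@H]1C(=O)C[C@@H]2C[C@@]1(CC(=O)OC)C[C@H]2O[Si](C)(C)C(C)(C)C
F2 | step 13 | corresponding C5 aldehyde | O=C[C@@](C)(C(OC)OC)[C@@H]1C(=O)C[C@@H]2C[C@@]1(CC(=O)OC)C[C@H]2O[Si](C)(C)C(C)(C)C
F3 | step 9 | tertiary β-hydroxy ester at C8 (from 11, mixture at C8) | COC(=O)CC1(O)C[C@@H](CC(=O)C[C@](C)(C(OC)OC)COC(=O)c2ccccc2)[C@H](O[Si](C)(C)C(C)(C)C)C1
F4 | step 21 | 3-ol silyl ether (from 24) | C[C@@]12CC[C@H](O)[C@@](C)(C(=O)OC(C)(C)C)[C@H]1[C@H](C(=O)OC)[C@@]13C[C@@H](CC[C@@H]21)[C@H](O[Si](C)(C)C(C)(C)C)C3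
F5 | step 21 | 3,16-diol | C[C@@]12CC[C@H](O)[C@@](C)(C(=O)OC(C)(C)C)[C@H]1[C@H](C(=O)OC)[C@@]13C[C@@H](CC[C@@H]21)[C@H](O)C3
F6 | step 21 | 3-hydroxy-16-ketone | C[C@@]12CC[C@H](O)[C@@](C)(C(=O)OC(C)(C)C)[C@H]1[C@H](C(=O)OC)[C@@]13C[C@@H](CC[C@@H]21)C(=O)C3
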